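## Retrosynthetic overview

1. Target 22 ⇐ silyl ether 21 ⇐ 8α-alcohol 19, esterified with inversion at C8 (Mitsunobu).
2. Key disconnection C7–C8: the bromomethyl-butenolide of 17 is turned into an allylchromium, so that C7 (the β-carbon of the unsaturated lactone, normally an acceptor) attacks the C8 aldehyde. This closes the ten-membered ring, creates the exocyclic methylene and sets C7 and C8 from C6.
3. Ring order: the lactone ring is made first, as a butenolide, by ring-closing metathesis of the 2-(bromomethyl)acrylate 15; the ten-membered carbocycle is made second, in the key step.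
4. Acyclic chain: C1=C10 by Wittig reaction with formyl ylide 4; C3–C4 by Heck coupling with allyl alcohol; C4=C5 geometry by hydroxyl-directed hydroalumination–iodination; C6 by catalytic asymmetric alkynylation of crotonaldehyde.

Assumption: germacrane atom labels C1–C15 are used in the explanations, and (R,R)-ProPhenol is taken to deliver the alkynyl group to the Re face of the enal (the (S,S)-ligand is used if the sense proves opposite).

## Route

Step 1
Reactants: 1 [2-(1,3-dioxolan-2-yl)ethyl]triphenylphosphonium bromide; 2 ethyl formate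
Product: 4 3-(1,3-dioxolan-2-yl)-2-(triphenyl-λ5-phosphanylidene)propanal, via phosphonium ylide 3 (not isolated)
Conditions: KOtBu, THF, 0 °C; then HCO2Et, 0 °C → rt
Reagents that add atoms: none
Why: Deprotonation gives the non-stabilised ylide, which is C-formylated by ethyl formate (acylation of a phosphonium ylide, the released ethoxide removing the remaining α-proton) to give the stabilised α-formyl ylide carrying C14, C10, C9 and masked C8; no stereocentre is involved.

Step 2
Reactants: 5 tert-butyldimethyl(prop-2-yn-1-yloxy)silane; 6 (E)-but-2-enal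
Product: 8 (4S,5E)-1-[(tert-butyldimethylsilyl)oxy]hept-5-en-2-yn-4-ol, via alkynyl(methyl)zinc 7 (not isolated)
Conditions: Me2Zn, (R,R)-ProPhenol (2,6-bis{[(R)-2-(hydroxydiphenylmethyl)pyrrolidin-1-yl]methyl}-4-methylphenol, 10 mol%), Ph3PO (20 mol%), PhMe, 0 → 4 °C; aq. work-up
Reagents that add atoms: none
Why: Zinc–ProPhenol catalysed asymmetric alkynylation of an enal, in which the dinuclear zinc catalyst delivers the alkynyl group to the Re face of crotonaldehyde and so sets C6 (S here, R in the target because the substituent priorities change later).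

Step 3
Reactants: 8 (4S,5E)-1-[(tert-butyldimethylsilyl)oxy]hept-5-en-2-yn-4-ol
Product: 10 (2Z,4S,5E)-1-[(tert-butyldimethylsilyl)oxy]-2-iodohepta-2,5-dien-4-ol, via cyclic alkenylalanate 9 (not isolated)
Conditions: NaAlH2(OCH2CH2OMe)2, THF, 0 °C → rt; then I2, −78 → 0 °C
Reagents that add atoms: iodine, II
Why: Hydroxyl-directed trans-hydroalumination of the propargylic alcohol puts H on C5 and aluminium on C4 in a five-membered alkenylalanate, and iodinolysis with retention gives the (Z)-iodide with iodine cis to C6, which fixes the C4=C5 geometry of the target.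

Step 4
Reactants: 10 (2Z,4S,5E)-1-[(tert-butyldimethylsilyl)oxy]-2-iodohepta-2,5-dien-4-ol; 11 prop-2-en-1-ol
Product: 12 (4E,6S,7E)-4-{[(tert-butyldimethylsilyl)oxy]methyl}-6-hydroxynona-4,7-dienal
Conditions: Pd(OAc)2 (5 mol%), Bu4NCl, NaHCO3, DMF, 35 °C
Reagents that add atoms: none
Why: Jeffery-type Heck reaction of an alkenyl iodide with allyl alcohol, in which carbopalladation at the terminal carbon, β-hydride elimination toward the carbinol carbon and enol tautomerisation give the 4-enal (C3–C2–C1) with retention of the alkenyl geometry (C3 cis to C6).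

Step 5
Reactants: 12 (4E,6S,7E)-4-{[(tert-butyldimethylsilyl)oxy]methyl}-6-hydroxynona-4,7-dienal; 4 3-(1,3-dioxolan-2-yl)-2-(triphenyl-λ5-phosphanylidene)propanal
Product: 13 (2E,6E,8S,9E)-6-{[(tert-butyldimethylsilyl)oxy]methyl}-2-[(1,3-dioxolan-2-yl)methyl]-8-hydroxyundeca-2,6,9-trienal
Conditions: PhMe, 85 °C
Reagents that add atoms: none
Why: Wittig olefination with a stabilised α-formyl ylide gives the (E)-2-substituted enal (C2 trans to the formyl group, hence cis to C9 as the ring needs) and stops there because the conjugated, α-branched product aldehyde does not react further.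

Step 6
Reactants: 13 (2E,6E,8S,9E)-6-{[(tert-butyldimethylsilyl)oxy]methyl}-2-[(1,3-dioxolan-2-yl)methyl]-8-hydroxyundeca-2,6,9-trienal; 14 2-(bromomethyl)prop-2-enoic acid
Product: 15 (2E,4S,5E,9E)-6-{[(tert-butyldimethylsilyl)oxy]methyl}-11-(1,3-dioxolan-2-yl)-10-formylundeca-2,5,9-trien-4-yl 2-(bromomethyl)prop-2-enoate
Conditions: DCC, DMAP (5 mol%), CH2Cl2, −10 → 0 °C
Reagents that add atoms: none
Why: Steglich esterification of the only free hydroxyl proceeds with retention at C6, and catalytic DMAP at low temperature leaves the allylic bromide untouched.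

Step 7
Reactants: 15 (2E,4S,5E,9E)-6-{[(tert-butyldimethylsilyl)oxy]methyl}-11-(1,3-dioxolan-2-yl)-10-formylundeca-2,5,9-trien-4-yl 2-(bromomethyl)prop-2-enoate
Product: 16 (5R)-3-(bromomethyl)-5-[(1E,5E)-2-{[(tert-butyldimethylsilyl)oxy]methyl}-7-(1,3-dioxolan-2-yl)-6-formylhepta-1,5-dien-1-yl]furan-2(5H)-one
Conditions: second-generation Grubbs catalyst RuCl2(=CHPh)(PCy3)(H2IMes) (7 mol%), PhMe (5 mM), 80 °C
Reagents that add atoms: none
Why: Ring-closing metathesis between the propenyl group and the 1,1-disubstituted acrylate closes the butenolide with loss of propene, the trisubstituted alkenes being inert and C6 untouched (descriptor becomes R only through the new priorities).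

Step 8
Reactants: 16 (5R)-3-(bromomethyl)-5-[(1E,5E)-2-{[(tert-butyldimethylsilyl)oxy]methyl}-7-(1,3-dioxolan-2-yl)-6-formylhepta-1,5-dien-1-yl]furan-2(5H)-one
Product: 17 (5R)-3-(bromomethyl)-5-[(1E,5E)-2-{[(tert-butyldimethylsilyl)oxy]methyl}-6-formyl-8-oxoocta-1,5-dien-1-yl]furan-2(5H)-one
Conditions: PPTS (30 mol%), acetone/H2O 9:1, 45 °C; crude product used at once
Reagents that add atoms: water, O
Why: Mild acid-catalysed acetal hydrolysis frees the C8 aldehyde while the weakly acidic, base-free medium spares the primary silyl ether, the allylic bromide and the base-sensitive γ-alkenyl butenolide.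

Step 9
Reactants: 17 (5R)-3-(bromomethyl)-5-[(1E,5E)-2-{[(tert-butyldimethylsilyl)oxy]methyl}-6-formyl-8-oxoocta-1,5-dien-1-yl]furan-2(5H)-one
Product: 19 (3aR,4S,6E,10E,11aR)-10-{[(tert-butyldimethylsilyl)oxy]methyl}-4-hydroxy-3-methylidene-2-oxo-2,3,3a,4,5,8,9,11a-octahydrocyclodeca[b]furan-6-carbaldehyde, via allylchromium dichloride 18 (not isolated)
Conditions: CrCl2 (8 equiv), THF, rt; 17 added by syringe pump over 12 h (final 2 mM); then H2O
Reagents that add atoms: none
Why: Intramolecular Nozaki–Hiyama–Kishi (Barbier-type) allylation in which CrCl2 converts the allylic bromide into an allylchromium whose γ-carbon C7 adds to the C8 aldehyde, closing the ten-membered ring and shifting the alkene to the exocyclic position; attack anti to the C5 substituent of the butenolide gives the trans-lactone (7R), the chair transition state of the ring-locked E-allylchromium with C9 equatorial gives the 7,8-anti 8α-alcohol (8S), and the C14 enal is spared because closure onto it would need an E-alkene in a nine-membered ring.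

Step 10
Reactants: 19 (3aR,4S,6E,10E,11aR)-10-{[(tert-butyldimethylsilyl)oxy]methyl}-4-hydroxy-3-methylidene-2-oxo-2,3,3a,4,5,8,9,11a-octahydrocyclodeca[b]furan-6-carbaldehyde; 20 (2S)-2-methylbutanoic acid
Product: 21 (3aR,4R,6E,10E,11aR)-10-{[(tert-butyldimethylsilyl)oxy]methyl}-6-formyl-3-methylidene-2-oxo-2,3,3a,4,5,8,9,11a-octahydrocyclodeca[b]furan-4-yl (2S)-2-methylbutanoate
Conditions: PPh3, DIAD, PhMe, 0 °C → rt (betaine pre-formed before 19 is added)
Reagents that add atoms: none
Why: Mitsunobu esterification displaces the activated C8 oxygen by the carboxylate with SN2 inversion, turning the 8α-alcohol into the 8β (8R) ester without touching the stereocentre of the acid.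

Step 11
Reactants: 21 (3aR,4R,6E,10E,11aR)-10-{[(tert-butyldimethylsilyl)oxy]methyl}-6-formyl-3-methylidene-2-oxo-2,3,3a,4,5,8,9,11a-octahydrocyclodeca[b]furan-4-yl (2S)-2-methylbutanoate
Product: 22 (3aR,4R,6E,10E,11aR)-6-formyl-10-(hydroxymethyl)-3-methylidene-2-oxo-2,3,3a,4,5,8,9,11a-octahydrocyclodeca[b]furan-4-yl (2S)-2-methylbutanoate
Conditions: HF·pyridine, THF/pyridine, 0 °C → rt
Reagents that add atoms: none
Why: Fluoride-mediated desilylation under buffered, non-basic conditions frees the C15 alcohol without affecting the enal, the ester or the α-methylene lactone.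

## Compound list

1 | [2-(1,3-dioxolan-2-yl)ethyl]triphenylphosphonium bromide | [Br-].C1COC(CC[P+](c2ccccc2)(c2ccccc2)c2ccccc2)O1 | starting material
2 | ethyl formate | CCOC=O | starting material
3 | [2-(1,3-dioxolan-2-yl)ethylidene]triphenyl-λ5-phosphane (non-stabilised ylide) | C1COC(CC=P(c2ccccc2)(c2ccccc2)c2ccccc2)O1 | intermediate
4 | 3-(1,3-dioxolan-2-yl)-2-(triphenyl-λ5-phosphanylidene)propanal | O=CC(CC1OCCO1)=P(c1ccccc1)(c1ccccc1)c1ccccc1 | intermediate
5 | tert-butyldimethyl(prop-2-yn-1-yloxy)silane | C#CCO[Si](C)(C)C(C)(C)C | starting material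
6 | (E)-but-2-enal (crotonaldehyde) | C/C=C/C=O | starting material
7 | methyl{3-[(tert-butyldimethylsilyl)oxy]prop-1-yn-1-yl}zinc | C[Zn]C#CCO[Si](C)(C)C(C)(C)C | intermediate
8 | (4S,5E)-1-[(tert-butyldimethylsilyl)oxy]hept-5-en-2-yn-4-ol | C/C=C/[C@H](O)C#CCO[Si](C)(C)C(C)(C)C | intermediate
9 | sodium (5S)-3-{[(tert-butyldimethylsilyl)oxy]methyl}-2,2-bis(2-methoxyethoxy)-5-[(1E)-prop-1-en-1-yl]-2,5-dihydro-1,2-oxaluminol-2-uide (cyclic alkenylalanate) | [Na+].C/C=C/[C@H]1C=C(CO[Si](C)(C)C(C)(C)C)[Al-](OCCOC)(OCCOC)O1 | intermediate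
10 | (2Z,4S,5E)-1-[(tert-butyldimethylsilyl)oxy]-2-iodohepta-2,5-dien-4-ol | C/C=C/[C@H](O)/C=C(\I)CO[Si](C)(C)C(C)(C)C | intermediate
11 | prop-2-en-1-ol (allyl alcohol) | C=CCO | starting material
12 | (4E,6S,7E)-4-{[(tert-butyldimethylsilyl)oxy]methyl}-6-hydroxynona-4,7-dienal | C/C=C/[C@H](O)/C=C(\CCC=O)CO[Si](C)(C)C(C)(C)C | intermediate
13 | (2E,6E,8S,9E)-6-{[(tert-butyldimethylsilyl)oxy]methyl}-2-[(1,3-dioxolan-2-yl)methyl]-8-hydroxyundeca-2,6,9-trienal | C/C=C/[C@H](O)/C=C(\CC/C=C(/C=O)CC1OCCO1)CO[Si](C)(C)C(C)(C)C | intermediate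
14 | 2-(bromomethyl)prop-2-enoic acid | C=C(CBr)C(=O)O | starting material
15 | (2E,4S,5E,9E)-6-{[(tert-butyldimethylsilyl)oxy]methyl}-11-(1,3-dioxolan-2-yl)-10-formylundeca-2,5,9-trien-4-yl 2-(bromomethyl)prop-2-enoate | C/C=C/[C@H](OC(=O)C(=C)CBr)/C=C(\CC/C=C(/C=O)CC1OCCO1)CO[Si](C)(C)C(C)(C)C | intermediate
16 | (5R)-3-(bromomethyl)-5-[(1E,5E)-2-{[(tert-butyldimethylsilyl)oxy]methyl}-7-(1,3-dioxolan-2-yl)-6-formylhepta-1,5-dien-1-yl]furan-2(5H)-one | O=C1O[C@H](/C=C(\CC/C=C(/C=O)CC2OCCO2)CO[Si](C)(C)C(C)(C)C)C=C1CBr | intermediate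
17 | (5R)-3-(bromomethyl)-5-[(1E,5E)-2-{[(tert-butyldimethylsilyl)oxy]methyl}-6-formyl-8-oxoocta-1,5-dien-1-yl]furan-2(5H)-one | O=C1O[C@H](/C=C(\CC/C=C(/C=O)CC=O)CO[Si](C)(C)C(C)(C)C)C=C1CBr | intermediate
18 | dichloro{[(5R)-5-[(1E,5E)-2-{[(tert-butyldimethylsilyl)oxy]methyl}-6-formyl-8-oxoocta-1,5-dien-1-yl]-2-oxo-2,5-dihydrofuran-3-yl]methyl}chromium (allylchromium of trivalent chromium) | O=C1O[C@H](/C=C(\CC/C=C(/C=O)CC=O)CO[Si](C)(C)C(C)(C)C)C=C1C[Cr](Cl)Cl | intermediate
19 | (3aR,4S,6E,10E,11aR)-10-{[(tert-butyldimethylsilyl)oxy]methyl}-4-hydroxy-3-methylidene-2-oxo-2,3,3a,4,5,8,9,11a-octahydrocyclodeca[b]furan-6-carbaldehyde (6α,12-trans-lactone, H7α, 8α-OH, both ring alkenes ring-cis) | C=C1C(=O)O[C@@H]2/C=C(/CO[Si](C)(C)C(C)(C)C)CC/C=C(/C=O)C[C@H](O)[C@@H]12 | intermediate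
20 | (2S)-2-methylbutanoic acid | CC[C@H](C)C(=O)O | starting material
21 | (3aR,4R,6E,10E,11aR)-10-{[(tert-butyldimethylsilyl)oxy]methyl}-6-formyl-3-methylidene-2-oxo-2,3,3a,4,5,8,9,11a-octahydrocyclodeca[b]furan-4-yl (2S)-2-methylbutanoate (8β-ester) | C=C1C(=O)O[C@@H]2/C=C(/CO[Si](C)(C)C(C)(C)C)CC/C=C(/C=O)C[C@@H](OC(=O)[C@@H](C)CC)[C@@H]12 | intermediate
22 | (3aR,4R,6E,10E,11aR)-6-formyl-10-(hydroxymethyl)-3-methylidene-2-oxo-2,3,3a,4,5,8,9,11a-octahydrocyclodeca[b]furan-4-yl (2S)-2-methylbutanoate | C=C1C(=O)O[C@@H]2/C=C(/CO)CC/C=C(/C=O)C[C@@H](OC(=O)[C@@H](C)CC)[C@@H]12 | target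

## Step count and risks

Total steps: 11. Longest linear sequence: 10 (steps 2–11); step 1 is a one-step side branch that joins at step 5.

Steps most likely to fail:

**Step 9 (macrocyclisation).** The allylchromium 18 can fragment by β-elimination of the lactone carboxylate, or oligomerise, before it finds the C8 aldehyde. The 8α outcome also rests on intermolecular precedent for ring-locked E-allylmetals. Fallback, setting out from 16 and returning at 19: replace the reductively generated organochromium by an isolable allylboron nucleophile that cannot fragment, and unmask the aldehyde only afterwards. Bromide 16 is borylated (B2pin2, Pd2(dba)3, PhMe, 50 °C, no base) to (5R)-5-[(1E,5E)-2-{[(tert-butyldimethylsilyl)oxy]methyl}-7-(1,3-dioxolan-2-yl)-6-formylhepta-1,5-dien-1-yl]-3-[(4,4,5,5-tetramethyl-1,3,2-dioxaborolan-2-yl)methyl]furan-2(5H)-one F3. The acetal is hydrolysed as in step 8 to the dialdehyde allylboronate F4. F4 is then heated at 2 mM in PhMe with Sc(OTf)3 (10 mol%); intramolecular allylboration through the same chair arrangement gives the pinacol borate of the macrocyclic alcohol F5, which is hydrolysed on work-up to 19.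

**Step 10 (Mitsunobu inversion at C8).** The hindered ring carbinol may eliminate toward C9, or the phosphine may add to the α-methylene lactone. Fallback, setting out from 19 and returning at 21: abandon the redox condensation for a sulfonate displacement. Alcohol 19 is converted (Tf2O, pyridine, CH2Cl2, −40 °C) into (3aS,4S,6E,10E,11aR)-10-{[(tert-butyldimethylsilyl)oxy]methyl}-6-formyl-3-methylidene-2-oxo-2,3,3a,4,5,8,9,11a-octahydrocyclodeca[b]furan-4-yl trifluoromethanesulfonate F6. F6 is displaced with inversion by caesium (2S)-2-methylbutanoate F7 (made from 20 and Cs2CO3; 18-crown-6, PhMe, rt) to give 21. If the macrocyclisation should instead deliver the 8β-alcohol directly, that epimer is simply esterified with 20 under Steglich conditions.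

**Step 4 (Heck coupling with allyl alcohol).** The hindered alkenyl iodide may give dienol or isomerised products instead of the 4-enal. Fallback, setting out from 10 and returning at 12: switch to a B-alkyl Suzuki–Miyaura coupling. 3,3-Diethoxyprop-1-ene is hydroborated with 9-BBN to 9-(3,3-diethoxypropyl)-9-borabicyclo[3.3.1]nonane F1. F1 is coupled with 10 (PdCl2(dppf), AsPh3, Cs2CO3, DMF/THF/H2O, rt) to (2E,4S,5E)-6-{[(tert-butyldimethylsilyl)oxy]methyl}-9,9-diethoxynona-2,5-dien-4-ol F2. The acetal of F2 is hydrolysed with oxalic acid on wet silica gel (CH2Cl2, rt) to aldehyde 12, at the cost of one extra step.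

## Further compounds

F1 | step 4 | 9-(3,3-diethoxypropyl)-9-borabicyclo[3.3.1]nonane | CCOC(CCB1C2CCCC1CCC2)OCC
F2 | step 4 | (2E,4S,5E)-6-{[(tert-butyldimethylsilyl)oxy]methyl}-9,9-diethoxynona-2,5-dien-4-ol | C/C=C/[C@H](O)/C=C(\CCC(OCC)OCC)CO[Si](C)(C)C(C)(C)C
F3 | step 9 | (5R)-5-[(1E,5E)-2-{[(tert-butyldimethylsilyl)oxy]methyl}-7-(1,3-dioxolan-2-yl)-6-formylhepta-1,5-dien-1-yl]-3-[(4,4,5,5-tetramethyl-1,3,2-dioxaborolan-2-yl)methyl]furan-2(5H)-one | O=C1O[C@H](/C=C(\CC/C=C(/C=O)CC2OCCO2)CO[Si](C)(C)C(C)(C)C)C=C1CB1OC(C)(C)C(C)(C)O1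
F4 | step 9 | (5R)-5-[(1E,5E)-2-{[(tert-butyldimethylsilyl)oxy]methyl}-6-formyl-8-oxoocta-1,5-dien-1-yl]-3-[(4,4,5,5-tetramethyl-1,3,2-dioxaborolan-2-yl)methyl]furan-2(5H)-one | O=C1O[C@H](/C=C(\CC/C=C(/C=O)CC=O)CO[Si](C)(C)C(C)(C)C)C=C1CB1OC(C)(C)C(C)(C)O1
F5 | step 9 | (3aR,4S,6E,10E,11aR)-10-{[(tert-butyldimethylsilyl)oxy]methyl}-3-methylidene-2-oxo-4-[(4,4,5,5-tetramethyl-1,3,2-dioxaborolan-2-yl)oxy]-2,3,3a,4,5,8,9,11a-octahydrocyclodeca[b]furan-6-carbaldehyde | C=C1C(=O)O[C@@H]2/C=C(/CO[Si](C)(C)C(C)(C)C)CC/C=C(/C=O)C[C@H](OB3OC(C)(C)C(C)(C)O3)[C@@H]12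
F6 | step 10 | (3aS,4S,6E,10E,11aR)-10-{[(tert-butyldimethylsilyl)oxy]methyl}-6-formyl-3-methylidene-2-oxo-2,3,3a,4,5,8,9,11a-octahydrocyclodeca[b]furan-4-yl trifluoromethanesulfonate | C=C1C(=O)O[C@@H]2/C=C(/CO[Si](C)(C)C(C)(C)C)CC/C=C(/C=O)C[C@H](OS(=O)(=O)C(F)(F)F)[C@@H]12
F7 | step 10 | caesium (2S)-2-methylbutanoate | [Cs+].CC[C@H](C)C(=O)[O-]
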